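Numbering of the target: ring A has C1 (bears the ester carbonyl), C2 (ether O), C3 (CHO), C4 (OH), C5 (H), C6 (CH3); ring B has C1' (bears the lactone C=O), C2' (OH), C3' (CH2OAc), C4' (ester O), C5' (ether O), C6' (bears the lactol CH, S).
Retrosynthesis: the (S)-lactol goes back to the racemate; the acetate, free phenols, lactol OH, 3'-CH2–O bond and C3 formyl group go back to a bromo depsidone with a phthalide and a 3'-methyl group on ring B; then the ester bond C(=O)–O4' of the seven-membered ring is cut, then ring A at C2–C3 and C1–C6, and last the alkynyl ether bond O5'–C(sp).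
Enabling feature: the ring-A segment C3–C4(O)–C5(H)–C6(CH3) is the diene C3–C6 of 4-methoxy-6-methyl-2-pyrone (the O-methyl ether of triacetic acid lactone), and C1 with its carboxyl carbon and C2 with the ether oxygen O5' are the two alkyne carbons of a 3-aryloxypropiolate, so the hindered diaryl ether oxygen is in place before ring A exists.
Forward order: ring B is built from methyl 2,4-dihydroxy-3-methylbenzoate and closed to the five-membered phthalide lactone; the alkynyl ether is made; ring A arises by pyrone Diels–Alder reaction and loss of CO2; the seven-membered depsidone ring is closed by lactonisation; then both ring-B benzylic carbons are oxidised, bromine is exchanged for CHO, the methyl ethers are removed and the primary alcohol is acetylated.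
Stereochemistry: C6' is the only stereocentre and is a hemiacetal carbon; it is formed racemic (step 12) and the (S) enantiomer is selected in the last step by chromatography on a chiral stationary phase.
Key step: step 10

Remark on the chemistry: the free lactol can epimerise through its ring-opened formyl acid when acid, base or protic solvent is present. It is assumed to hold its configuration in cold, aprotic, neutral media, as the anomers of reducing sugars do, so the (S) enantiomer is separated only at the very end. By the sequence rules (ring O > OH > aryl C > H) the target centre is S. Target numbering is also used for the precursors of rings A and B.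

Step 1
Reactants: 1 methyl 2,4-dihydroxy-3-methylbenzoate
Product: 2 methyl 5-bromo-2,4-dihydroxy-3-methylbenzoate
Conditions: NBS (1.0 equiv), MeCN, 0 °C
Reagents that add atoms: N-bromosuccinimide, O=C1CCC(=O)N1Br
Why: Electrophilic aromatic bromination should go to C5 (future C5'), which is para to the 2-OH and ortho to the 4-OH and is the only activated free position, C6 being meta to both hydroxyl groups.

Step 2
Reactants: 2 methyl 5-bromo-2,4-dihydroxy-3-methylbenzoate
Product: 3 methyl 5-bromo-2-hydroxy-4-[(4-methoxybenzyl)oxy]-3-methylbenzoate
Conditions: 4-methoxybenzyl chloride (1.05 equiv), K2CO3 (1.1 equiv), NaI (cat.), DMF, 20 °C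
Reagents that add atoms: 4-methoxybenzyl chloride, COc1ccc(CCl)cc1
Why: Williamson etherification should be selective for the 4-OH (future O4'), which is para to the ester and the more acidic phenol, because the 2-OH is tied up in a hydrogen bond to the ester carbonyl.

Step 3
Reactants: 3 methyl 5-bromo-2-hydroxy-4-[(4-methoxybenzyl)oxy]-3-methylbenzoate
Product: 4 methyl 5-bromo-2-methoxy-4-[(4-methoxybenzyl)oxy]-3-methylbenzoate
Conditions: MeI (3 equiv), K2CO3 (2 equiv), DMF, 50 °C
Reagents that add atoms: iodomethane, CI
Why: Williamson O-methylation of the remaining chelated phenol under more forcing conditions gives a methyl ether that is inert to the later radical bromination and is removable by BCl3 because it sits ortho to a carbonyl group.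

Step 4
Reactants: 4 methyl 5-bromo-2-methoxy-4-[(4-methoxybenzyl)oxy]-3-methylbenzoate
Product: 6 methyl 5-hydroxy-2-methoxy-4-[(4-methoxybenzyl)oxy]-3-methylbenzoate, via aryl pinacol boronate 5 (not isolated)
Conditions: bis(pinacolato)diboron, PdCl2[1,1'-bis(diphenylphosphino)ferrocene] (5 mol %), potassium acetate, 1,4-dioxane, 90 °C; then 30 % H2O2, 1 M NaOH, THF, 0 °C
Reagents that add atoms: hydrogen peroxide, OO; bis(pinacolato)diboron, CC1(C)OB(OC1(C)C)B1OC(C)(C)C(C)(C)O1 (its atoms stay only in 5)
Why: Miyaura borylation of the aryl bromide followed by oxidation of the C–B bond (aryl shift from boron to oxygen) should place the O5' phenol on the brominated carbon without touching the ester or the benzyl ether.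

Step 5
Reactants: 6 methyl 5-hydroxy-2-methoxy-4-[(4-methoxybenzyl)oxy]-3-methylbenzoate
Product: 7 4-hydroxy-7-methoxy-5-[(4-methoxybenzyl)oxy]-6-methylisobenzofuran-1(3H)-one (ring-B phthalide; the free OH is O5')
Conditions: 37 % aq. CH2O (5 equiv), NaOH (2 equiv), H2O/THF, 0 to 20 °C; then 1 M HCl to pH 3
Reagents that add atoms: formaldehyde, C=O
Why: Lederer–Manasse hydroxymethylation should occur at the only free carbon ortho to the phenoxide (C6'), and the new benzylic alcohol closes onto the neighbouring ester (5-exo-trig lactonisation, completed on acidification) as in the classical phthalide synthesis from 3-hydroxybenzoates and formaldehyde.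

Step 6
Reactants: 8 propiolic acid
Product: 9 4-methoxybenzyl propiolate
Conditions: 4-methoxybenzyl chloride (1.0 equiv), KHCO3 (1.1 equiv), DMF, 20 °C
Reagents that add atoms: 4-methoxybenzyl chloride, COc1ccc(CCl)cc1
Why: O-alkylation of the carboxylate (SN2 at the benzylic chloride) should give the ester with a base too weak to add to the triple bond.

Step 7
Reactants: 9 4-methoxybenzyl propiolate
Product: 10 4-methoxybenzyl 3-bromopropiolate
Conditions: NBS (1.1 equiv), AgNO3 (10 mol %), acetone, 20 °C
Reagents that add atoms: N-bromosuccinimide, O=C1CCC(=O)N1Br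
Why: Silver-catalysed bromination of the terminal alkyne through the silver acetylide is the standard route to 3-bromopropiolates.

Step 8
Reactants: 7 4-hydroxy-7-methoxy-5-[(4-methoxybenzyl)oxy]-6-methylisobenzofuran-1(3H)-one; 10 4-methoxybenzyl 3-bromopropiolate
Product: 11 4-methoxybenzyl 3-({7-methoxy-5-[(4-methoxybenzyl)oxy]-6-methyl-1-oxo-1,3-dihydroisobenzofuran-4-yl}oxy)prop-2-ynoate
Conditions: NaH (1.0 equiv), THF, 0 °C; the phenoxide solution is then added slowly to 10 (1.3 equiv), THF, −78 to −20 °C; product kept dry and used at once
Reagents that add atoms: none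
Why: Proposed new method: the sodium phenoxide of 7 should add to the bromine-bearing carbon of 10 (conjugate addition to the alkynoate), and the allenolate so formed should expel bromide, whose C–Br bond lies in the plane of the enolate π system, to restore the triple bond (addition–elimination at an sp carbon), inverse addition and the two ortho substituents of the phenoxide holding back a second addition; the closest known reactions are substitutions of acceptor-substituted haloalkynes by thiolates and amide anions and the base-catalysed addition of phenols to propiolates.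

Step 9
Reactants: 12 4-methoxy-6-methyl-2H-pyran-2-one
Product: 13 3-bromo-4-methoxy-6-methyl-2H-pyran-2-one
Conditions: NBS (1.05 equiv), MeCN, 20 °C, dark
Reagents that add atoms: N-bromosuccinimide, O=C1CCC(=O)N1Br
Why: Electrophilic bromination should take C3, the nucleophilic α-carbon of the vinylogous ester in 4-methoxy-2-pyrones, which marks the later formyl site.

Step 10
Reactants: 11 4-methoxybenzyl 3-(aryloxy)prop-2-ynoate (aryl = the phthalide unit of 7); 13 3-bromo-4-methoxy-6-methyl-2H-pyran-2-one
Product: 15 4-methoxybenzyl 3-bromo-4-methoxy-2-({7-methoxy-5-[(4-methoxybenzyl)oxy]-6-methyl-1-oxo-1,3-dihydroisobenzofuran-4-yl}oxy)-6-methylbenzoate, via bridged bicyclic lactone 14 (not isolated)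
Conditions: 13 (3 equiv), 11 (0.5 M), 1,2-dichlorobenzene, 2,6-di-tert-butyl-4-methylphenol (cat.), 4 Å molecular sieves, 170 °C, sealed tube, argon
Reagents that add atoms: none
Why: Proposed new method: the diene C3=C4–C5=C6 of pyrone 13 should add to the triple bond of 11 in a concerted, asynchronous [4+2] cycloaddition that forms C2–C3 (pyrone C3 to the oxygen-bearing alkyne carbon) and C1–C6 (pyrone C6 to the ester-bearing alkyne carbon), and the bridged lactone 14 then loses CO2 by retro-[4+2] reaction. The closest known reaction type is the thermal Diels–Alder/decarboxylation of 2-pyrones, including 4-alkoxy and 3-bromo members, with propiolates and acetylenedicarboxylates to give benzoates; a 3-aryloxypropiolate has not been used as the alkyne. Ring A is closed as a six-membered carbocycle by intermolecular cycloaddition, both ring bonds being made in this step, and it becomes aromatic in the same flask by extrusion of CO2. No stereocentre remains, since the two bridgehead centres of 14 are formed racemic and are erased on aromatisation, so no control element is needed. The step needs a single regiochemistry, secured by matched polarity: the 4-methoxy group and the ring oxygen make pyrone C3 the nucleophilic diene terminus and the ester makes the aryloxy-bearing carbon of 11 the electrophilic alkyne terminus, so bromine ends at C3 next to the ether oxygen at C2 and the methyl group at C6 next to the carboxyl at C1. The aryloxy donor lowers the reactivity of the alkyne, which is met by excess pyrone, high concentration and 170 °C under acid-free and water-free conditions.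

Step 11
Reactants: 15 4-methoxybenzyl 3-bromo-4-methoxy-2-(aryloxy)-6-methylbenzoate
Product: 17 bromo phthalide depsidone (ring A: 3-Br, 4-OMe, 6-CH3; ring B: 2'-OMe, 3'-CH3, lactone C1'(C=O)–O–C6'H2; the rings joined by the ester C1–C(=O)–O4' and the ether C2–O5' in a seven-membered ring), via hydroxy acid 16 (not isolated)
Conditions: CF3CO2H/CH2Cl2 (1:4), anisole (5 equiv), 0 to 20 °C; evaporate with toluene; then (CF3CO)2O (3 equiv), toluene, 20 °C
Reagents that add atoms: none
Why: Acidolysis should remove both 4-methoxybenzyl groups (ester and ether) as the stabilised benzylic cation, which anisole traps, and the mixed trifluoroacetic anhydride of the hindered benzoic acid, the standard activation for aryl esters of 2,6-disubstituted benzoic acids, then acylates the freed O4' phenol intramolecularly (7-exo-trig lactonisation).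

Step 12
Reactants: 17 bromo phthalide depsidone
Product: 19 depsidone with 3'-CH2OCH3 and C6'H(OCH3) (3-methoxyphthalide acetal, racemic at C6'), otherwise as 17, via dibromide 18 (not isolated)
Conditions: NBS (2.2 equiv), AIBN (10 mol %), PhCF3, 85 °C; filter, evaporate; then AgOSO2CF3 (2.2 equiv), 2,6-lutidine (2.5 equiv), MeOH/CH2Cl2, 0 to 20 °C
Reagents that add atoms: methanol, CO; N-bromosuccinimide, O=C1CCC(=O)N1Br (its bromine stays only in 18)
Why: Wohl–Ziegler bromination should take the two most activated benzylic positions, the 3'-methyl group flanked by two oxygen substituents and the phthalide CH2 (benzylic and next to oxygen), in preference to the ring-A methyl group ortho to the ester carbonyl, and silver-assisted methanolysis then turns both bromides into methyl ethers that survive the formylation; the step is placed before any aldehyde is present and creates C6' as a racemic centre.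

Step 13
Reactants: 19 bromo depsidone with 3'-CH2OCH3 and C6'H(OCH3)
Product: 20 the corresponding 3-formyl depsidone (C3–CHO in place of C3–Br, racemic at C6')
Conditions: Pd(OAc)2 (3 mol %), di(1-adamantyl)-n-butylphosphine (9 mol %), CO/H2 (1:1, 5 bar), TMEDA (0.75 equiv), toluene, 100 °C
Reagents that add atoms: carbon monoxide, [C-]#[O+]
Why: Palladium-catalysed reductive carbonylation (formylation of an aryl bromide with synthesis gas) should work because zerovalent palladium with a bulky electron-rich phosphine inserts into the hindered C3–Br bond, CO insertion gives the acyl complex and hydrogenolysis releases the aldehyde at the carbon marked by bromine.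

Step 14
Reactants: 20 3-formyl depsidone with four O-methyl groups
Product: 21 racemic salazinic acid (ring A: 3-CHO, 4-OH, 6-CH3; ring B: 2'-OH, 3'-CH2OH, lactol C6'H(OH))
Conditions: BCl3 (8 equiv), CH2Cl2, −78 to 0 °C; then THF/H2O, NaHCO3, 0 to 20 °C; acidify to pH 3
Reagents that add atoms: water, O
Why: Lewis-acid ether cleavage should remove both aryl methyl groups through boron chelates with the ortho carbonyl groups (CHO at C3, lactone C=O at C1'), cleave the benzylic and acetal methyl ethers via their chlorides, and on aqueous work-up give the benzylic alcohol and the lactol while the depsidone ester stays intact.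

Step 15
Reactants: 21 racemic salazinic acid
Product: 22 racemic galbinic acid (3'-CH2OAc)
Conditions: AcCl (1.1 equiv), 2,4,6-collidine (2 equiv), THF, −78 to −40 °C
Reagents that add atoms: acetyl chloride, CC(Cl)=O
Why: Kinetically selective O-acylation with acetyl chloride and a hindered pyridine base should take the primary alcohol, because both phenols are chelated to carbonyl groups and the lactol hydroxyl is a less nucleophilic hemiacetal OH.

Step 16
Reactants: 22 racemic galbinic acid
Product: 23 (S)-galbinic acid
Conditions: preparative HPLC on immobilised amylose tris(3,5-dimethylphenylcarbamate), n-heptane/THF with 0.1 % HCO2H, 5 °C; fractions evaporated below 10 °C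
Reagents that add atoms: none
Why: Resolution by chromatography on a chiral stationary phase makes no bond but selects the (S) antipode of the racemic hemiacetal (to be assigned by comparing measured and computed circular dichroism), and the (R) fraction can be re-equilibrated through the open formyl acid and passed again.

Compound list
1 | methyl 2,4-dihydroxy-3-methylbenzoate | COC(=O)c1ccc(O)c(C)c1O | starting material
2 | methyl 5-bromo-2,4-dihydroxy-3-methylbenzoate | COC(=O)c1cc(Br)c(O)c(C)c1O | intermediate
3 | methyl 5-bromo-2-hydroxy-4-[(4-methoxybenzyl)oxy]-3-methylbenzoate | COC(=O)c1cc(Br)c(OCc2ccc(OC)cc2)c(C)c1O | intermediate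
4 | methyl 5-bromo-2-methoxy-4-[(4-methoxybenzyl)oxy]-3-methylbenzoate | COC(=O)c1cc(Br)c(OCc2ccc(OC)cc2)c(C)c1OC | intermediate
5 | methyl 2-methoxy-4-[(4-methoxybenzyl)oxy]-3-methyl-5-(4,4,5,5-tetramethyl-1,3,2-dioxaborolan-2-yl)benzoate (not isolated) | COC(=O)c1cc(B2OC(C)(C)C(C)(C)O2)c(OCc2ccc(OC)cc2)c(C)c1OC | intermediate
6 | methyl 5-hydroxy-2-methoxy-4-[(4-methoxybenzyl)oxy]-3-methylbenzoate | COC(=O)c1cc(O)c(OCc2ccc(OC)cc2)c(C)c1OC | intermediate
7 | 4-hydroxy-7-methoxy-5-[(4-methoxybenzyl)oxy]-6-methylisobenzofuran-1(3H)-one | O=C1OCc2c(O)c(OCc3ccc(OC)cc3)c(C)c(OC)c12 | intermediate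
8 | propiolic acid | C#CC(=O)O | starting material
9 | 4-methoxybenzyl propiolate | C#CC(=O)OCc1ccc(OC)cc1 | intermediate
10 | 4-methoxybenzyl 3-bromopropiolate | BrC#CC(=O)OCc1ccc(OC)cc1 | intermediate
11 | 4-methoxybenzyl 3-({7-methoxy-5-[(4-methoxybenzyl)oxy]-6-methyl-1-oxo-1,3-dihydroisobenzofuran-4-yl}oxy)prop-2-ynoate | COc1ccc(COC(=O)C#COc2c(OCc3ccc(OC)cc3)c(C)c(OC)c3C(=O)OCc23)cc1 | intermediate
12 | 4-methoxy-6-methyl-2H-pyran-2-one | COC1=CC(=O)OC(C)=C1 | starting material
13 | 3-bromo-4-methoxy-6-methyl-2H-pyran-2-one | COC1=C(Br)C(=O)OC(C)=C1 | intermediate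
14 | 4-methoxybenzyl 4-bromo-8-methoxy-1-methyl-3-oxo-5-(aryloxy)-2-oxabicyclo[2.2.2]octa-5,7-diene-6-carboxylate, aryl = phthalide unit of 11, racemic (not isolated) | BrC12C(=O)OC(C)(C=C1OC)C(C(=O)OCc1ccc(OC)cc1)=C2Oc1c(OCc2ccc(OC)cc2)c(C)c(OC)c2C(=O)OCc12 | intermediate
15 | 4-methoxybenzyl 3-bromo-4-methoxy-2-({7-methoxy-5-[(4-methoxybenzyl)oxy]-6-methyl-1-oxo-1,3-dihydroisobenzofuran-4-yl}oxy)-6-methylbenzoate | COc1ccc(COC(=O)c2c(C)cc(OC)c(Br)c2Oc2c(OCc3ccc(OC)cc3)c(C)c(OC)c3C(=O)OCc23)cc1 | intermediate
16 | 3-bromo-2-[(5-hydroxy-7-methoxy-6-methyl-1-oxo-1,3-dihydroisobenzofuran-4-yl)oxy]-4-methoxy-6-methylbenzoic acid (not isolated) | Cc1c(OC)c2C(=O)OCc2c(Oc2c(Br)c(OC)cc(C)c2C(O)=O)c1O | intermediate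
17 | bromo phthalide depsidone (ring A 3-Br, 4-OMe, 6-CH3; ring B 2'-OMe, 3'-CH3, C6'H2 lactone) | Cc1c(OC)c2c(c3c1OC(=O)c1c(C)cc(OC)c(Br)c1O3)COC2=O | intermediate
18 | depsidone as 17 with 3'-CH2Br and C6'HBr, racemic (not isolated) | BrCc1c(OC)c2c(c3c1OC(=O)c1c(C)cc(OC)c(Br)c1O3)C(Br)OC2=O | intermediate
19 | depsidone as 17 with 3'-CH2OCH3 and C6'H(OCH3), racemic | COCc1c(OC)c2c(c3c1OC(=O)c1c(C)cc(OC)c(Br)c1O3)C(OC)OC2=O | intermediate
20 | depsidone as 19 with C3–CHO in place of C3–Br, racemic | COCc1c(OC)c2c(c3c1OC(=O)c1c(C)cc(OC)c(C=O)c1O3)C(OC)OC2=O | intermediate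
21 | racemic salazinic acid | OCc1c(O)c2c(c3c1OC(=O)c1c(C)cc(O)c(C=O)c1O3)C(O)OC2=O | intermediate
22 | racemic galbinic acid | CC(=O)OCc1c(O)c2c(c3c1OC(=O)c1c(C)cc(O)c(C=O)c1O3)C(O)OC2=O | intermediate
23 | (S)-galbinic acid | CC(=O)OCc1c(O)c2c(c3c1OC(=O)c1c(C)cc(O)c(C=O)c1O3)[C@@H](O)OC2=O | target

Total steps: 16. Longest linear sequence: 13 (steps 1–5, 8, 10–16).

Steps most likely to fail

Step 10. The cycloaddition may stall because the aryloxy donor on the reacting alkyne carbon raises the LUMO of 11 and both bond-forming carbons are crowded. Thermal breakdown or hydration of the ynol ether, or bonding in the reversed orientation, could then overtake it. The fallback uses known reactions only and sets out from 13, 10 and 7. Bromopyrone 13 is heated with bromopropiolate 10 (toluene, 120 °C, sealed tube). Haloalkynoates are established dienophiles, and the same polarity match places the alkyne bromine next to the pyrone bromine, so the bridged adduct F1 should lose CO2 to give 4-methoxybenzyl 2,3-dibromo-4-methoxy-6-methylbenzoate F2. Phenol 7 is then joined to F2 by an Ullmann ether synthesis (Cu2O, Cs2CO3, pyridine, 115 °C). This should take the bromide ortho to the ester, which is activated and can chelate copper, in preference to the one between bromine and methoxy. The product is 15, where the route is rejoined. The ring-A construction is kept; only the C–O bond is made after ring A instead of before it.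

Step 8. The phenoxide may add a second time to the product to give a ketene acetal, may attack bromine instead of carbon, or the ynol ether may be hydrated during isolation. The fallback sets out from 7 and 9. DABCO-catalysed conjugate addition of phenol 7 to propiolate 9 (CH2Cl2, 20 °C) should give 4-methoxybenzyl (E)-3-(aryloxy)acrylate F3. Bromine adds to the enol ether double bond at −78 °C to give 4-methoxybenzyl 2,3-dibromo-3-(aryloxy)propanoate F4, from which triethylamine removes HBr to give 4-methoxybenzyl (Z)-2-bromo-3-(aryloxy)acrylate F5. Anti elimination of HBr with KN(SiMe3)2 (THF, −78 °C), the classical dehydrohalogenation of a vinyl bromide to an alkyne, then gives 11, where the route is rejoined.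

Step 16. The hemiacetal may epimerise on the column or while the fractions are concentrated, by opening to the formyl acid. The fallback sets out from 22. The lactol OH and both phenols are silylated (Et3SiOSO2CF3, 2,6-lutidine, CH2Cl2, −78 °C) to give the racemic tris(triethylsilyl) ether of galbinic acid F6, in which C6' is a configurationally fixed mixed acetal. F6 is resolved on the same chiral phase to give the single-enantiomer tris(triethylsilyl) ether F7, which has the spatial arrangement of 23; its descriptor is R because O–Si outranks the ring oxygen. HF·pyridine (THF, −20 °C) then cleaves the three O–Si bonds without breaking either C–O bond at the acetal carbon and gives 23.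

Further compounds
F1 | step 10 | 4-methoxybenzyl 4,5-dibromo-8-methoxy-1-methyl-3-oxo-2-oxabicyclo[2.2.2]octa-5,7-diene-6-carboxylate (racemic, not isolated) | BrC12C(=O)OC(C)(C=C1OC)C(C(=O)OCc1ccc(OC)cc1)=C2Br
F2 | step 10 | 4-methoxybenzyl 2,3-dibromo-4-methoxy-6-methylbenzoate | COc1ccc(COC(=O)c2c(C)cc(OC)c(Br)c2Br)cc1
F3 | step 8 | 4-methoxybenzyl (E)-3-(aryloxy)acrylate, aryl = phthalide unit of 7 | COc1ccc(COC(=O)/C=C/Oc2c(OCc3ccc(OC)cc3)c(C)c(OC)c3C(=O)OCc23)cc1
F4 | step 8 | 4-methoxybenzyl 2,3-dibromo-3-(aryloxy)propanoate (racemic diastereomer mixture, not isolated) | COc1ccc(COC(=O)C(Br)C(Br)Oc2c(OCc3ccc(OC)cc3)c(C)c(OC)c3C(=O)OCc23)cc1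
F5 | step 8 | 4-methoxybenzyl (Z)-2-bromo-3-(aryloxy)acrylate | COc1ccc(COC(=O)/C(Br)=C/Oc2c(OCc3ccc(OC)cc3)c(C)c(OC)c3C(=O)OCc23)cc1
F6 | step 16 | racemic galbinic acid tris(triethylsilyl) ether (O4, O2' and lactol O silylated) | CC(=O)OCc1c(O[Si](CC)(CC)CC)c2c(c3c1OC(=O)c1c(C)cc(O[Si](CC)(CC)CC)c(C=O)c1O3)C(O[Si](CC)(CC)CC)OC2=O
F7 | step 16 | (R)-configured tris(triethylsilyl) ether with the spatial arrangement of 23 | CC(=O)OCc1c(O[Si](CC)(CC)CC)c2c(c3c1OC(=O)c1c(C)cc(O[Si](CC)(CC)CC)c(C=O)c1O3)[C@@H](O[Si](CC)(CC)CC)OC2=O
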